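**Plan**

1. Locants and rings: the three stilbene units carry the locant suffixes a, b and c. Ring A (4-oxyphenyl) sits on C-7a, ring B (C-9a to C-14a, O on C-11a and C-13a) on C-8a, ring C (2,4-dioxyphenyl) on C-7b, ring D (central, C-9b to C-14b, O on C-11b and C-13b) on C-8b (a CH2 group), ring E (2,4-dioxyphenyl) on C-7c, ring F (3,5-dioxyphenyl) on C-8c. "Tetracyclic core" = ring D fused to the dihydrofuran O-11b/C-7a/C-8a/C-10b and to the seven-membered ring C-8a/C-9a/C-10a/C-7b/C-8b/C-9b/C-10b, which is fused to ring B; "pentacyclic core" = this core plus the dihydrofuran O-13b/C-7c/C-8c/C-14b.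
2. Retrosynthesis: (a) cut O-13b–C-7c and C-14b–C-8c to give tetracyclic phenol 14 and 4-hydroxystilbene 17; (b) cut C-7b–C-10a (seven-membered ring) to stilbene 12; (c) cut C-9b–C-8b (Heck) to bromide 10; (d) cut C-7a–C-8a (carbene C–H insertion) to benzophenone 6; (e) cut the aryl–CO bond to 5-bromoresorcinol and 3,5-dimethoxybenzoic acid.
3. Forward: benzophenone, first dihydrofuran, stilbene, seven-membered ring, free 13b-OH, second dihydrofuran by oxidative [3+2] union of 14 with 17 (two fragments joined, two stereocentres set), global demethylation.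
4. Stereochemistry: C-8a from catalyst-controlled carbene C–H insertion; C-7a by acid equilibration to the trans ring; C-7b by substrate-controlled Friedel–Crafts closure; C-8c from the chiral environment of the folded tetracycle in the key coupling; C-7c trans to C-8c in the ring closure.
5. Enabling feature: in ring D the free 13b-OH has one open, doubly activated neighbour, C-14b (ortho to O-13b, para to O-11b; C-10b is quaternary, C-12b lies between two oxygens). Ring D can therefore bond through C-14b and O-13b to C-8c and C-7c of an oxidised 4-hydroxystilbene, whose own 4-OH is regenerated on ring closure.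

Key step: step 10

Assumption: Rh2(R-PTAD)4 is taken to give the 8aR centre in step 5; should the sense of induction be the opposite, Rh2(S-PTAD)4 is used with no other change.

**Route**

Step 1
Reactants: 1 5-bromoresorcinol; 2 3,5-dimethoxybenzoic acid
Product: 3 (2-bromo-4,6-dihydroxyphenyl)(3,5-dimethoxyphenyl)methanone
Conditions: BF3·OEt2 (neat), 90 °C; aq. NaOAc work-up
Reagents that add atoms: none
Why: Friedel–Crafts acylation of a resorcinol occurs para to one OH and ortho to the other, and for a 5-substituted resorcinol at the carbon next to that substituent, not between the two OH groups, which places the aroyl group beside bromine.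

Step 2
Reactants: 3 (2-bromo-4,6-dihydroxyphenyl)(3,5-dimethoxyphenyl)methanone
Product: 4 [4-(benzyloxy)-2-bromo-6-hydroxyphenyl](3,5-dimethoxyphenyl)methanone
Conditions: BnBr (1.05 equiv), K2CO3 (1.1 equiv), acetone, 55 °C
Reagents that add atoms: benzyl bromide, BrCc1ccccc1
Why: Williamson etherification is selective for the 4-OH because the 6-OH is held in a hydrogen bond to the ketone and shielded by the aroyl group.

Step 3
Reactants: 4 [4-(benzyloxy)-2-bromo-6-hydroxyphenyl](3,5-dimethoxyphenyl)methanone; 5 4-methoxybenzyl chloride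
Product: 6 {4-(benzyloxy)-2-bromo-6-[(4-methoxyphenyl)methoxy]phenyl}(3,5-dimethoxyphenyl)methanone
Conditions: K2CO3, n-Bu4NI (cat.), DMF, 60 °C
Reagents that add atoms: none
Why: Williamson etherification of the remaining chelated phenol under more forcing conditions installs the O–CH2–aryl group whose carbon becomes C-7a and whose arene becomes ring A.

Step 4
Reactants: 6 {4-(benzyloxy)-2-bromo-6-[(4-methoxyphenyl)methoxy]phenyl}(3,5-dimethoxyphenyl)methanone
Product: 7 hydrazone of ketone 6 (E/Z mixture)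
Conditions: N2H4·H2O (excess), AcOH (cat.), EtOH, 100 °C (sealed tube)
Reagents that add atoms: hydrazine, NN
Why: Hydrazone condensation is driven by excess hydrazine and heat because the carbonyl is flanked by two ortho substituents, and the electron-rich aryl bromide should be inert to hydrazine without a metal catalyst.

Step 5
Reactants: 7 hydrazone of ketone 6
Product: 10 (2R,3R)-6-(benzyloxy)-4-bromo-3-(3,5-dimethoxyphenyl)-2-(4-methoxyphenyl)-2,3-dihydro-1-benzofuran (trans), via diazo compound 8 (not isolated), via cis-dihydrobenzofuran 9 (not isolated)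
Conditions: MnO2 (8 equiv), CH2Cl2, 0 °C; filtration; Rh2(R-PTAD)4 (1 mol %), CH2Cl2, 0 °C to rt; then TFA (5 equiv), 0 °C to rt
Reagents that add atoms: none
Why: MnO2 dehydrogenates the hydrazone to the diaryldiazomethane, whose donor/donor rhodium carbene undergoes enantioselective 1,5 C–H insertion into the O–CH2Ar group (the catalyst fixes C-3 of the benzofuran, which is C-8a, and the ring forms cis), and TFA then equilibrates C-2, which is C-7a, to the trans isomer through reversible ionisation of the 4-methoxybenzylic C–O bond.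

Step 6
Reactants: 10 (2R,3R)-6-(benzyloxy)-4-bromo-3-(3,5-dimethoxyphenyl)-2-(4-methoxyphenyl)-2,3-dihydro-1-benzofuran; 11 2,4-dimethoxystyrene
Product: 12 (2R,3R)-6-(benzyloxy)-4-[(E)-2-(2,4-dimethoxyphenyl)ethenyl]-3-(3,5-dimethoxyphenyl)-2-(4-methoxyphenyl)-2,3-dihydro-1-benzofuran
Conditions: Pd(OAc)2 (5 mol %), P(t-Bu)3·HBF4 (10 mol %), K2CO3, DMF, 100 °C
Reagents that add atoms: none
Why: Mizoroki–Heck arylation of the terminal styrene carbon with syn β-hydride elimination should give the E-stilbene, and the bulky electron-rich phosphine copes with the mono-ortho-substituted, electron-rich aryl bromide.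

Step 7
Reactants: 12 (2R,3R)-stilbene
Product: 13 (7aR,8aR,7bR)-13b-O-benzyl-4a,11a,13a,2b,4b-penta-O-methyl tetracyclic core
Conditions: TFA (10 equiv), CH2Cl2, 0 °C to rt
Reagents that add atoms: none
Why: Intramolecular Friedel–Crafts alkylation: protonation at C-8b gives the 2,4-dimethoxybenzylic cation at C-7b, which is captured by either (equivalent) ortho carbon of ring B to close the seven-membered ring, and the C-8a centre fixes the fold of the forming ring so that ring C ends pseudo-equatorial (H-7b anti to H-8a, 7bR), as in the acid-induced conversion of ε-viniferin into ampelopsin B.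

Step 8
Reactants: 13 13b-O-benzyl tetracyclic core
Product: 14 (7aR,8aR,7bR)-4a,11a,13a,2b,4b-penta-O-methyl tetracyclic core (13b-OH free)
Conditions: H2 (1 atm), Pd/C (10 %), EtOAc/MeOH, rt
Reagents that add atoms: none
Why: Hydrogenolysis cleaves the aryl benzyl ether under neutral conditions, under which the methyl ethers and the cyclic benzylic aryl ether should survive.

Step 9
Reactants: 15 4-bromo-3-methoxyphenol; 16 3,5-dimethoxystyrene
Product: 17 4-[(E)-2-(3,5-dimethoxyphenyl)ethenyl]-3-methoxyphenol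
Conditions: Pd(OAc)2 (5 mol %), P(t-Bu)3·HBF4 (10 mol %), K2CO3, DMF, 100 °C
Reagents that add atoms: none
Why: Mizoroki–Heck coupling tolerates the free phenol and should give the E-stilbene with its 4-OH free for oxidation in the next step.

Step 10
Reactants: 14 tetracyclic phenol; 17 4-[(E)-2-(3,5-dimethoxyphenyl)ethenyl]-3-methoxyphenol
Product: 19 (7aR,8aR,7bR,7cS,8cS)-4a,11a,13a,2b,4b,2c,11c,13c-octa-O-methyl pentacyclic core (4c-OH free), via p-quinone methide 18 (not isolated)
Conditions: Ag2O (3 equiv), 17 (3 equiv, syringe pump over 6 h), CH2Cl2/acetone 3:1, 4 Å MS, rt, dark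
Reagents that add atoms: none
Why: Ag2O oxidises both phenols to phenoxyl radicals; the quinone-methide radical of 17 (spin at C-8c) couples with C-14b of the phenoxyl radical of 14, tautomerisation rearomatises ring D to p-quinone methide 18, and the 13b-OH then adds to C-7c, regenerating the 4c-phenol. The closest known reactions are the Ag2O-mediated β–5 oxidative coupling of 4-hydroxyarylalkenes to trans-2-aryl-2,3-dihydrobenzofurans (δ-viniferin, dehydrodiferulate) and the biomimetic 8–10′ coupling of resveratrol to ε-viniferin. The dihydrofuran ring closes by 5-exo-trig oxa-Michael addition onto the exocyclic quinone-methide carbon. C-7c is set in this closure by C-8c (aryl groups trans, and the closure is reversible, so trans is also the thermodynamic outcome), whereas C-8c is set in the C–C coupling, in which the chiral tetracycle decides which face of the stilbene radical carbon bonds to C-14b. The step needs cross-coupling in preference to homocoupling of 17 (one free OH on each partner, 17 added slowly so that its radical stays dilute), bond formation at C-14b (ortho to O-13b and para to O-11b, while C-10b is quaternary and C-12b lies between two oxygens) and approach of the stilbene radical on the more open face of ring D. The puckered seven-membered ring places ring B and ring C unequally on the two faces of ring D next to C-14b, which should steer the stilbene radical, with its quinone-methide arm over O-13b, to the open face and so to the 7cS,8cS ring, although this bias is remote and is the weakest element of control.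

Step 11
Reactants: 19 octa-O-methyl pentacyclic core
Product: 20 target, (7aR,8aR,7bR,7cS,8cS)-nonaphenol
Conditions: BBr3 (20 equiv), CH2Cl2, −78 °C to rt; MeOH, then aq. NaHCO3
Reagents that add atoms: none
Why: Lewis-acid demethylation of the eight aryl methyl ethers, as used for permethylated oligostilbenes; C-8a, C-8c and C-7b cannot epimerise, and any reversible opening at C-7a–O or C-7c–O recloses to the trans rings.

**Compound list**

1 | 5-bromoresorcinol | Oc1cc(O)cc(Br)c1 | starting material
2 | 3,5-dimethoxybenzoic acid | COc1cc(OC)cc(C(=O)O)c1 | starting material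
3 | (2-bromo-4,6-dihydroxyphenyl)(3,5-dimethoxyphenyl)methanone | O=C(c1cc(OC)cc(OC)c1)c1c(O)cc(O)cc1Br | intermediate
4 | [4-(benzyloxy)-2-bromo-6-hydroxyphenyl](3,5-dimethoxyphenyl)methanone | O=C(c1cc(OC)cc(OC)c1)c1c(O)cc(OCc2ccccc2)cc1Br | intermediate
5 | 4-methoxybenzyl chloride | COc1ccc(CCl)cc1 | starting material
6 | {4-(benzyloxy)-2-bromo-6-[(4-methoxyphenyl)methoxy]phenyl}(3,5-dimethoxyphenyl)methanone | O=C(c1cc(OC)cc(OC)c1)c1c(OCc2ccc(OC)cc2)cc(OCc2ccccc2)cc1Br | intermediate
7 | hydrazone of 6 (E/Z mixture) | NN=C(c1cc(OC)cc(OC)c1)c1c(OCc2ccc(OC)cc2)cc(OCc2ccccc2)cc1Br | intermediate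
8 | 5-(benzyloxy)-1-bromo-2-[diazo(3,5-dimethoxyphenyl)methyl]-3-[(4-methoxyphenyl)methoxy]benzene | [N-]=[N+]=C(c1cc(OC)cc(OC)c1)c1c(OCc2ccc(OC)cc2)cc(OCc2ccccc2)cc1Br | intermediate
9 | (2S,3R)-6-(benzyloxy)-4-bromo-3-(3,5-dimethoxyphenyl)-2-(4-methoxyphenyl)-2,3-dihydro-1-benzofuran (cis) | COc1ccc([C@H]2Oc3cc(OCc4ccccc4)cc(Br)c3[C@H]2c2cc(OC)cc(OC)c2)cc1 | intermediate
10 | (2R,3R)-6-(benzyloxy)-4-bromo-3-(3,5-dimethoxyphenyl)-2-(4-methoxyphenyl)-2,3-dihydro-1-benzofuran (trans) | COc1ccc([C@@H]2Oc3cc(OCc4ccccc4)cc(Br)c3[C@H]2c2cc(OC)cc(OC)c2)cc1 | intermediate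
11 | 2,4-dimethoxystyrene | C=Cc1ccc(OC)cc1OC | starting material
12 | (2R,3R)-6-(benzyloxy)-4-[(E)-2-(2,4-dimethoxyphenyl)ethenyl]-3-(3,5-dimethoxyphenyl)-2-(4-methoxyphenyl)-2,3-dihydro-1-benzofuran | COc1ccc([C@@H]2Oc3cc(OCc4ccccc4)cc(/C=C/c4ccc(OC)cc4OC)c3[C@H]2c2cc(OC)cc(OC)c2)cc1 | intermediate
13 | (7aR,8aR,7bR)-13b-O-benzyl-4a,11a,13a,2b,4b-penta-O-methyl tetracyclic core (ring A on C-7a, ring C on C-7b) | COc1ccc([C@@H]2Oc3cc(OCc4ccccc4)cc4c3[C@H]2c2cc(OC)cc(OC)c2[C@@H](c2ccc(OC)cc2OC)C4)cc1 | intermediate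
14 | (7aR,8aR,7bR)-4a,11a,13a,2b,4b-penta-O-methyl tetracyclic core, 13b-OH free | COc1ccc([C@@H]2Oc3cc(O)cc4c3[C@H]2c2cc(OC)cc(OC)c2[C@@H](c2ccc(OC)cc2OC)C4)cc1 | intermediate
15 | 4-bromo-3-methoxyphenol | COc1cc(O)ccc1Br | starting material
16 | 3,5-dimethoxystyrene | C=Cc1cc(OC)cc(OC)c1 | starting material
17 | 4-[(E)-2-(3,5-dimethoxyphenyl)ethenyl]-3-methoxyphenol | COc1cc(O)ccc1/C=C/c1cc(OC)cc(OC)c1 | intermediate
18 | (7aR,8aR,7bR,8cS)-p-quinone methide: phenol 14 carrying at C-14b the group CH(3,5-dimethoxyphenyl)–CH=(2-methoxy-4-oxocyclohexa-2,5-dien-1-ylidene) | COc1ccc([C@@H]2Oc3cc(O)c(c4c3[C@H]2c2cc(OC)cc(OC)c2[C@@H](c2ccc(OC)cc2OC)C4)[C@H](c2cc(OC)cc(OC)c2)C=C2C=CC(=O)C=C2OC)cc1 | intermediate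
19 | (7aR,8aR,7bR,7cS,8cS)-4a,11a,13a,2b,4b,2c,11c,13c-octa-O-methyl pentacyclic core, 4c-OH free (ring E on C-7c, ring F on C-8c) | COc1ccc([C@@H]2Oc3cc4c(c5c3[C@H]2c2cc(OC)cc(OC)c2[C@@H](c2ccc(OC)cc2OC)C5)[C@H](c2cc(OC)cc(OC)c2)[C@@H](c2ccc(O)cc2OC)O4)cc1 | intermediate
20 | target, (7aR,8aR,7bR,7cS,8cS)-nonaphenol | Oc1ccc([C@@H]2Oc3cc4c(c5c3[C@H]2c2cc(O)cc(O)c2[C@@H](c2ccc(O)cc2O)C5)[C@H](c2cc(O)cc(O)c2)[C@@H](c2ccc(O)cc2O)O4)cc1 | target

**Step count and risks**

Total steps: 11. Longest linear sequence: 10 steps (steps 1–8, 10, 11); step 9 makes the second fragment.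

Steps most likely to fail:

1. Step 10. Homocoupling of the stilbene radical (8–8′ and 8–5′ modes) may outrun the cross-coupling. Coupling may also occur at C-12b or through oxygen. Facial discrimination in the C-14b–C-8c bond formation may be weak, giving the ring with the opposite configuration at C-7c and C-8c. Fallback, from 14 back to the route at 20, builds the ring stepwise under catalyst control. The bromomagnesium phenoxide of 14 (EtMgBr, toluene) adds ortho-specifically to 3,5-dimethoxybenzaldehyde to give the 14b-[hydroxy(3,5-dimethoxyphenyl)methyl] phenol F1. MnO2 oxidises it to the 14b-(3,5-dimethoxybenzoyl) phenol F2. 2,4-Dimethoxybenzyl chloride and K2CO3 in DMF give the 13b-O-(2,4-dimethoxybenzyl) ether F3, and hydrazine gives the hydrazone F4. MnO2 then gives the diazo compound F5, which with Rh2(S-PTAD)4 (the antipode of the step 5 catalyst, since the two dihydrofuran rings are pseudo-mirror images) undergoes C–H insertion to the 7c,8c-cis nona-O-methyl pentacyclic core F6. TFA equilibrates C-7c to give the all-trans nona-O-methyl pentacyclic core F7. BBr3 as in step 11 then gives 20.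

2. Step 5. Enantiofacial discrimination may be lost, and azine formation may compete, because the carbene carbon is flanked by bromine and the ether oxygen. Fallback, from 7 back to the route at 10, replaces asymmetric catalysis by resolution. Hydrazone 7 is oxidised with MnO2 and the diazo compound 8 is cyclised with achiral Rh2(OAc)4 to the racemic cis product, which is 9 together with its enantiomer, the (2R,3S)-cis-dihydrobenzofuran F8. TFA converts this into the racemic trans bromide, which is 10 together with its enantiomer, the (2S,3S)-trans-dihydrobenzofuran F9. Preparative chromatography on an amylose tris(3,5-dimethylphenylcarbamate) phase delivers 10.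

3. Step 11. The Lewis acid may ionise the C-7c–O bond (a 2,4-dioxygenated benzylic ether), leading to ring-opened bromides or Friedel–Crafts rearrangement, and demethylation may be incomplete. Fallback, from 14 back to the route at 20, removes the methyl groups before the sensitive ring exists. BBr3 in CH2Cl2 converts 14 into the fully phenolic (7aR,8aR,7bR)-tetracyclic hexaphenol F10. F10 is then coupled with commercial oxyresveratrol under horseradish peroxidase/H2O2 in aqueous acetone (the same oxidative [3+2] event, now free of protecting groups) to give 20 directly after reversed-phase HPLC, at the price of lower site selectivity among the free phenols.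

Further compounds
F1 | step 10 | (7aR,8aR,7bR)-14b-[hydroxy(3,5-dimethoxyphenyl)methyl] derivative of phenol 14 (carbinol epimers) | COc1ccc([C@@H]2Oc3cc(O)c(C(O)c5cc(OC)cc(OC)c5)c4c3[C@H]2c2cc(OC)cc(OC)c2[C@@H](c2ccc(OC)cc2OC)C4)cc1
F2 | step 10 | (7aR,8aR,7bR)-14b-(3,5-dimethoxybenzoyl) derivative of phenol 14 | COc1ccc([C@@H]2Oc3cc(O)c(C(=O)c5cc(OC)cc(OC)c5)c4c3[C@H]2c2cc(OC)cc(OC)c2[C@@H](c2ccc(OC)cc2OC)C4)cc1
F3 | step 10 | 13b-O-(2,4-dimethoxybenzyl) ether of F2 | COc1ccc([C@@H]2Oc3cc(OCc5ccc(OC)cc5OC)c(C(=O)c5cc(OC)cc(OC)c5)c4c3[C@H]2c2cc(OC)cc(OC)c2[C@@H](c2ccc(OC)cc2OC)C4)cc1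
F4 | step 10 | hydrazone of F3 | COc1ccc([C@@H]2Oc3cc(OCc5ccc(OC)cc5OC)c(C(=NN)c5cc(OC)cc(OC)c5)c4c3[C@H]2c2cc(OC)cc(OC)c2[C@@H](c2ccc(OC)cc2OC)C4)cc1
F5 | step 10 | diazo compound from F4 | COc1ccc([C@@H]2Oc3cc(OCc5ccc(OC)cc5OC)c(C(=[N+]=[N-])c5cc(OC)cc(OC)c5)c4c3[C@H]2c2cc(OC)cc(OC)c2[C@@H](c2ccc(OC)cc2OC)C4)cc1
F6 | step 10 | (7aR,8aR,7bR,7cR,8cS)-nona-O-methyl pentacyclic core (7c,8c-cis) | COc1ccc([C@@H]2Oc3cc4c(c5c3[C@H]2c2cc(OC)cc(OC)c2[C@@H](c2ccc(OC)cc2OC)C5)[C@H](c2cc(OC)cc(OC)c2)[C@H](c2ccc(OC)cc2OC)O4)cc1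
F7 | step 10 | (7aR,8aR,7bR,7cS,8cS)-nona-O-methyl pentacyclic core (all-trans) | COc1ccc([C@@H]2Oc3cc4c(c5c3[C@H]2c2cc(OC)cc(OC)c2[C@@H](c2ccc(OC)cc2OC)C5)[C@H](c2cc(OC)cc(OC)c2)[C@@H](c2ccc(OC)cc2OC)O4)cc1
F8 | step 5 | (2R,3S)-6-(benzyloxy)-4-bromo-3-(3,5-dimethoxyphenyl)-2-(4-methoxyphenyl)-2,3-dihydro-1-benzofuran (enantiomer of 9) | COc1ccc([C@@H]2Oc3cc(OCc4ccccc4)cc(Br)c3[C@@H]2c2cc(OC)cc(OC)c2)cc1
F9 | step 5 | (2S,3S)-6-(benzyloxy)-4-bromo-3-(3,5-dimethoxyphenyl)-2-(4-methoxyphenyl)-2,3-dihydro-1-benzofuran (enantiomer of 10) | COc1ccc([C@H]2Oc3cc(OCc4ccccc4)cc(Br)c3[C@@H]2c2cc(OC)cc(OC)c2)cc1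
F10 | step 11 | (7aR,8aR,7bR)-tetracyclic hexaphenol (fully demethylated 14) | Oc1ccc([C@@H]2Oc3cc(O)cc4c3[C@H]2c2cc(O)cc(O)c2[C@@H](c2ccc(O)cc2O)C4)cc1
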